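All constants were set for the occasion; the run is a simulation.

Do not take fast conversion of starting material for a high amount of target: in this scheme target goes on to its isomer after it forms, so the age of the product counts as well.

| flask | starting material | partner | time | remark |
|---|---|---|---|---|
| autumn | 5.0 mM | 1.10 equiv | 8.0 s | a closed flask charged with all of it at once and left for 8.0 s |
| dawn | 5.0 mM | 1.10 equiv |  | one stirred flow tank at steady state, fed with the mixture as stated, mean residence time 8.0 s |
| midnight | 5.0 mM (fed, over 8.00 s) | 1.10 equiv | 8.0 s | all but starting material at the start; starting material goes in evenly over 8.00 s, the run ends at 8.0 s |
| dusk | 5.0 mM | 1.10 equiv (fed, over 8.00 s) | 8.0 s | a stirred flask in which partner is dosed at a steady rate over 8.00 s without added volume, worked up at 8.0 s |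

    starting material ⇌ intermediate B (K1 = 5.8, k1 = 0.028 /s)
    target ⇌ isomer of the product (K2 = 2.6, k2 = 0.083 /s)
    starting material → target (k3 = 1.2 /s)
    starting material ⇌ intermediate A (K4 = 1.5, k4 = 0.075 /s)

- the stated concentrations are those of everything mixed, before any reaction; amounts are the same in each set-up
- the feed brings no volume worth counting
- run time (autumn): 8.0 s

- the set-up with the highest amount of target at the outlet or at the end, in percent of the starting material put in ("none" if the first two lie within 2 percentage points) (autumn / dawn / midnight / dusk / none)
- amount of target at the outlet or at the end, in percent of the starting material put in, autumn
- amount of target at the outlet or at the end, in percent of the starting material put in, dawn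
- amount of target at the outlet or at the end, in percent of the starting material put in, midnight
- amount of target at the outlet or at the end, in percent of the starting material put in, dusk

Turn the question round and ask what a tie between the first two set-ups needs. Take the equilibrium of step 2 as the zero of the scale: of the product, meaning target plus isomer of the product, a share of 27.8% is target at equilibrium. Any excess of target above that zero relaxes at 0.115 /s, forward and back steps together. Multiply this rate by the time in the flask to get the exposure number, here 0.919.

Step 3 runs at 1.2 /s, faster than that relaxation, so reckon product as formed at once. In autumn all of it then has the full age, and the target share is 56.6%. Partner stands in no rate law, so dusk reckons as autumn. In midnight, ages spread evenly from zero to the full run, which gives 75.0%. In dawn, ages follow the residence-time distribution of the tank, which gives 65.4%.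

Midnight and dawn hold my two highest shares, and they lie 9.6 percentage points apart, more than the margin of 2 points. A tie needs those two to lie within that margin, and on these shares they do not. These shares count the whole charge as product formed at once, so they are estimates and not amounts, and my reckoning stops there, with midnight ahead.

The forecast gives lower figures than my shares: 55.9% for autumn, 55.8% for dawn, 64.4% for midnight and 55.9% for dusk. It names midnight best, on the ground that “later-fed material has had less time to isomerise”.

The simulation gives 55.9% for autumn, 55.8% for dawn, 64.4% for midnight and 55.9% for dusk, so midnight is best. In midnight, 9.75% of the starting material still stands at the end. Now raise the exposure number: midnight left to 80.0 s has 9.20, larger than the 0.919 of the run, and its excess factor is 1.02 × 10⁻⁴. Against the zero of 27.8%, the amount of target in that midnight run is 27.4%.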